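Cuts (retrosynthetic order): first the C8–CH2 bond of the prenyl chain, leading back to a 7-O-(1,1-dimethylallyl) ether. Then O1–C2 of ring C (back to a β-keto dimethyl acetal), then C3–C1' (ring B returns to the carbon that becomes C2, giving a chalcone), and last the chalcone Cα=Cβ bond (methyl ketone + aldehyde).
Forward order: rings A and B are bought as arenes and joined by an aldol condensation. An oxidative 1,2-aryl shift rewires the three-carbon chain, ring C closes through O1–C2, and the prenyl group is added last by an O7→C8 [3,3] transfer.
Enabling feature: ring B sits on C3 of the pyran-4-one ring C, C2 is an unsubstituted CH at the aldehyde oxidation level, and the 4'-OMe lies para to C1', so ring B is an ideal bridging (phenonium) migrating group. On ring A, C8 is the only hydrogen-bearing carbon ortho to O7, because C6 carries OMe.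
Stereochemistry: the target has none to set. The sp3 centres that appear on the way (Cα of the acetal, C8 of the Claisen dienone) form racemic and disappear on aromatisation.

Key step: step 6

Remark on the chemistry: the target has no stereocentre, stereoaxis or stereogenic double bond. It is achiral, so the single constitution drawn is the only form and no asymmetric step or resolution is needed.

Step 1
Reactants: 1 2,4-dihydroxyacetophenone
Product: 2 4-benzyloxy-2-hydroxyacetophenone
Conditions: BnBr (1.05 equiv), K2CO3 (1.1 equiv), acetone, reflux
Reagents that add atoms: benzyl bromide, BrCc1ccccc1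
Why: Williamson etherification in which the 2-OH, hydrogen-bonded to the acetyl oxygen, is much less nucleophilic under weak base, so one equivalent of halide should alkylate only the 4-OH.

Step 2
Reactants: 2 4-benzyloxy-2-hydroxyacetophenone
Product: 4 4-benzyloxy-2,5-dihydroxyacetophenone, via potassium aryl sulfate 3 (not isolated)
Conditions: K2S2O8 (1.1 equiv), aq KOH, pyridine, 5 °C → rt; acidify (HCl), extract unchanged 2; then aq HCl, 85 °C
Reagents that add atoms: potassium peroxodisulfate, [K+].[K+].[O-]S(=O)(=O)OOS(=O)(=O)[O-]
Why: Elbs persulfate oxidation, in which the phenolate attacks the peroxide O–O bond through the carbon para to its oxygen (C5, also activated by the ortho benzyloxy group), the water-soluble sulfate 3 allows unchanged 2 to be recovered, and brief acid hydrolysis of the S–O bond should free the 5-OH without cleaving the benzyl ether.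

Step 3
Reactants: 4 4-benzyloxy-2,5-dihydroxyacetophenone
Product: 5 4-benzyloxy-2-hydroxy-5-methoxyacetophenone
Conditions: MeI (1.05 equiv), K2CO3 (1.1 equiv), acetone, N2, reflux
Reagents that add atoms: iodomethane, CI
Why: Chemoselective Williamson methylation, since of the two phenols only the new 5-OH is free of chelation to the ketone and should react with a single equivalent of iodomethane, with air excluded to protect the hydroquinone.

Step 4
Reactants: 5 4-benzyloxy-2-hydroxy-5-methoxyacetophenone
Product: 6 2,4-bis(benzyloxy)-5-methoxyacetophenone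
Conditions: BnBr (1.5 equiv), K2CO3, DMF, 80 °C
Reagents that add atoms: benzyl bromide, BrCc1ccccc1
Why: Williamson etherification under stronger conditions (polar aprotic solvent, heat, excess halide) should overcome the chelation of the 2-OH and cap the oxygen that must stay inert during the oxidative rearrangement.

Step 5
Reactants: 6 2,4-bis(benzyloxy)-5-methoxyacetophenone; 7 3,4-dimethoxybenzaldehyde (veratraldehyde)
Product: 8 (E)-1-[2,4-bis(benzyloxy)-5-methoxyphenyl]-3-(3,4-dimethoxyphenyl)prop-2-en-1-one (chalcone)
Conditions: KOH, EtOH, rt
Reagents that add atoms: none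
Why: Claisen–Schmidt condensation in which 6 is the only enolisable partner and 7 the only good electrophile, and E1cB loss of water should give the conjugated E-enone, whose geometry has no bearing on later steps.

Step 6
Reactants: 8 (E)-1-[2,4-bis(benzyloxy)-5-methoxyphenyl]-3-(3,4-dimethoxyphenyl)prop-2-en-1-one
Product: 9 racemic 1-[2,4-bis(benzyloxy)-5-methoxyphenyl]-2-(3,4-dimethoxyphenyl)-3,3-dimethoxypropan-1-one
Conditions: Tl(NO3)3·3H2O (1.1 equiv), MeOH–HC(OMe)3, rt
Reagents that add atoms: methanol, CO
Why: Tl(III) and methanol add across the enone C=C (oxythallation) with thallium on Cα and OMe on the benzylic Cβ; as the weak C–Tl bond ionises with reduction to Tl(I), ring B bridges Cα and Cβ as a phenonium ion and opens towards Cα, and the methoxy-stabilised cation left at Cβ takes up a second methanol. This is the established thallium(III) nitrate oxidative 1,2-aryl rearrangement of 2'-O-protected chalcones to 2-aryl-3,3-dimethoxypropan-1-ones, the flask counterpart of the isoflavone-synthase shift. It makes the future C3–C1' bond and two C–O bonds at the future C2, breaks the former Cβ–C1' bond and closes no ring, so no mode of closure applies here and ring C is closed from the acetal in step 7. Cα becomes a stereocentre with no controlling element, so 9 is racemic, which costs nothing because this carbon turns into sp2 C3 in step 7. Ring B must migrate faster than the aroyl group shifts, than solvent displaces thallium, and than the ortho oxygen cyclises to an aurone or flavone: the 4-OMe para to the migrating carbon gives ring B a high migratory aptitude that the electron-poor aroyl carbon lacks, and the benzyl cap on the 2'-oxygen removes the internal nucleophile and shields what would be a para-alkoxyphenol from oxidation. About one equivalent of oxidant limits attack on the alkoxy-rich rings, and trimethyl orthoformate consumes the water of the thallium salt so that the acetal rather than the free β-keto aldehyde is obtained.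

Step 7
Reactants: 9 racemic 1-[2,4-bis(benzyloxy)-5-methoxyphenyl]-2-(3,4-dimethoxyphenyl)-3,3-dimethoxypropan-1-one
Product: 11 7-hydroxy-6,3',4'-trimethoxyisoflavone (cladrastin), via debenzylated keto acetal 10 (not isolated)
Conditions: H2 (1 atm), 10% Pd/C, MeOH–EtOAc, rt; filter; then conc. HCl (cat.), MeOH, reflux
Reagents that add atoms: none
Why: Hydrogenolysis of both benzyl aryl ethers followed by acid-catalysed acetal ionisation, in which the freed 2'-OH captures the oxocarbenium carbon (6-exo-trig, O1–C2), loss of the second methanol across C2–C3 gives the aromatic pyran-4-one, and the 4'-OH cannot reach the chain and emerges as the 7-OH.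

Step 8
Reactants: 11 7-hydroxy-6,3',4'-trimethoxyisoflavone; 12 3-chloro-3-methylbut-1-yne
Product: 13 7-(2-methylbut-3-yn-2-yloxy)-6,3',4'-trimethoxyisoflavone
Conditions: K2CO3, CuI (10 mol %), DMF, 60 °C
Reagents that add atoms: none
Why: Copper-catalysed propargylic etherification, in which the copper acetylide of 12 ionises chloride to an allenylidene-type electrophile that the only free phenolate (O7) should attack at the tertiary carbon, where a direct SN2 displacement would be impossible.

Step 9
Reactants: 13 7-(2-methylbut-3-yn-2-yloxy)-6,3',4'-trimethoxyisoflavone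
Product: 14 7-(2-methylbut-3-en-2-yloxy)-6,3',4'-trimethoxyisoflavone (reverse-prenyl ether)
Conditions: H2 (1 atm), Lindlar catalyst (Pd/CaCO3, Pb-poisoned), quinoline, EtOAc, rt, stopped after 1 equiv H2
Reagents that add atoms: none
Why: Lindlar semihydrogenation, since the terminal alkyne binds the poisoned palladium far better than the product vinyl group or the conjugated trisubstituted C2=C3 bond of ring C, so uptake should stop at the alkene.

Step 10
Reactants: 14 7-(2-methylbut-3-en-2-yloxy)-6,3',4'-trimethoxyisoflavone
Product: 16 7-hydroxy-6,3',4'-trimethoxy-8-(3-methylbut-2-en-1-yl)isoflavone (target), via ortho-dienone 15 (not isolated)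
Conditions: PhNEt2, 170 °C, Ar
Reagents that add atoms: none
Why: Aromatic Claisen rearrangement, whose [3,3] shift inverts the allyl unit so that its CH2 terminus bonds to C8 (the only ortho carbon that can re-aromatise, C6 being blocked by OMe) and the former O-bound carbon becomes the Me2C= terminus, after which racemic dienone 15 enolises to the phenol while the amine solvent buffers acid traces that could close a chroman.

Compound list
1 | 2,4-dihydroxyacetophenone | CC(=O)c1ccc(O)cc1O | starting material
2 | 4-benzyloxy-2-hydroxyacetophenone | CC(=O)c1ccc(OCc2ccccc2)cc1O | intermediate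
3 | potassium 5-acetyl-2-benzyloxy-4-hydroxyphenyl sulfate (not isolated) | CC(=O)c1cc(OS(=O)(=O)[O-])c(OCc2ccccc2)cc1O.[K+] | intermediate
4 | 4-benzyloxy-2,5-dihydroxyacetophenone | CC(=O)c1cc(O)c(OCc2ccccc2)cc1O | intermediate
5 | 4-benzyloxy-2-hydroxy-5-methoxyacetophenone | CC(=O)c1cc(OC)c(OCc2ccccc2)cc1O | intermediate
6 | 2,4-bis(benzyloxy)-5-methoxyacetophenone | CC(=O)c1cc(OC)c(OCc2ccccc2)cc1OCc1ccccc1 | intermediate
7 | 3,4-dimethoxybenzaldehyde (veratraldehyde) | COc1ccc(C=O)cc1OC | starting material
8 | (E)-1-[2,4-bis(benzyloxy)-5-methoxyphenyl]-3-(3,4-dimethoxyphenyl)prop-2-en-1-one | COc1ccc(/C=C/C(=O)c2cc(OC)c(OCc3ccccc3)cc2OCc2ccccc2)cc1OC | intermediate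
9 | racemic 1-[2,4-bis(benzyloxy)-5-methoxyphenyl]-2-(3,4-dimethoxyphenyl)-3,3-dimethoxypropan-1-one | COC(OC)C(c1ccc(OC)c(OC)c1)C(=O)c1cc(OC)c(OCc2ccccc2)cc1OCc1ccccc1 | intermediate
10 | racemic 1-(2,4-dihydroxy-5-methoxyphenyl)-2-(3,4-dimethoxyphenyl)-3,3-dimethoxypropan-1-one (not isolated) | COC(OC)C(c1ccc(OC)c(OC)c1)C(=O)c1cc(OC)c(O)cc1O | intermediate
11 | 7-hydroxy-6,3',4'-trimethoxyisoflavone (cladrastin) | COc1ccc(-c2coc3cc(O)c(OC)cc3c2=O)cc1OC | intermediate
12 | 3-chloro-3-methylbut-1-yne | CC(C)(Cl)C#C | starting material
13 | 7-(2-methylbut-3-yn-2-yloxy)-6,3',4'-trimethoxyisoflavone | COc1ccc(-c2coc3cc(OC(C)(C)C#C)c(OC)cc3c2=O)cc1OC | intermediate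
14 | 7-(2-methylbut-3-en-2-yloxy)-6,3',4'-trimethoxyisoflavone | COc1ccc(-c2coc3cc(OC(C)(C)C=C)c(OC)cc3c2=O)cc1OC | intermediate
15 | racemic 3-(3,4-dimethoxyphenyl)-6-methoxy-8-(3-methylbut-2-en-1-yl)-8H-chromene-4,7-dione (Claisen ortho-dienone, not isolated) | COc1ccc(C2=COC3=C(C=C(OC)C(=O)C3CC=C(C)C)C2=O)cc1OC | intermediate
16 | 7-hydroxy-6,3',4'-trimethoxy-8-(3-methylbut-2-en-1-yl)isoflavone | COc1ccc(-c2coc3c(CC=C(C)C)c(O)c(OC)cc3c2=O)cc1OC | target

Total step count: 10.
Longest linear sequence: 10 steps (1 → 16). Compounds 7 and 12 enter as bought.

Steps most likely to fail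

Step 2 (Elbs oxidation). The chelated, acyl-deactivated phenolate may attack persulfate only sluggishly. The hydroquinone-type product may be over-oxidised by radical pathways in base, and some benzyl ether may be lost during the acid hydrolysis. The fallback replaces C–H oxidation by halogenation and C–O cross-coupling. Setting out from 2, NBS in MeCN at 0 °C should brominate the position para to the free phenol and give 1-(4-benzyloxy-5-bromo-2-hydroxyphenyl)ethanone F1. An Ullmann-type methoxylation (NaOMe, CuBr cat., MeOH–DMF, 110 °C), in which the phenolate form keeps the methyl ketone out of aldol chemistry, should then exchange bromide for methoxide. This comes back to the route at 5 and replaces steps 2 and 3 together.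

Step 6 (oxidative aryl shift). Thallium(III) nitrate may oxidise or nitrate the alkoxy-rich rings in competition with oxythallation, and solvent may be captured at Cα before the aryl group has moved. The fallback builds ring C first and forms C3–C1' by cross-coupling. Setting out from 5, heating with DMF dimethyl acetal should give (E)-1-(4-benzyloxy-2-hydroxy-5-methoxyphenyl)-3-(dimethylamino)prop-2-en-1-one F2. Iodine in MeOH should then cyclise and iodinate it to 7-benzyloxy-3-iodo-6-methoxychromen-4-one F3. Suzuki–Miyaura coupling with commercial 3,4-dimethoxyphenylboronic acid (Pd(PPh3)4, K2CO3, DME–H2O, 80 °C) should give 7-benzyloxy-6,3',4'-trimethoxyisoflavone F4. Hydrogenolysis of the single benzyl ether (H2, Pd/C, stopped after one equivalent) comes back to the route at 11.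

Step 10 (reverse-prenyl Claisen). The crowded tertiary allyl ether may lose its allyl group thermally by ionisation or retro-ene expulsion of isoprene before the [3,3] shift. The ortho-prenylphenol may also ring-close onto its own alkene. The fallback uses a primary allyl group, which cannot fragment in this way, and forms the trisubstituted alkene last. Setting out from 11, allyl bromide and K2CO3 in acetone should give 7-allyloxy-6,3',4'-trimethoxyisoflavone F5. Heating in PhNEt2 at 200 °C should move the allyl group to C8 through the transient racemic 8-allyl-3-(3,4-dimethoxyphenyl)-6-methoxy-8H-chromene-4,7-dione F6 and give 8-allyl-7-hydroxy-6,3',4'-trimethoxyisoflavone F7. Olefin cross-metathesis with excess 2-methylbut-2-ene (Grubbs second-generation catalyst, CH2Cl2, 40 °C) comes back to the route at 16 and also bypasses steps 8 and 9.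

Further compounds
F1 | step 2 | 1-(4-benzyloxy-5-bromo-2-hydroxyphenyl)ethanone | CC(=O)c1cc(Br)c(OCc2ccccc2)cc1O
F2 | step 6 | (E)-1-(4-benzyloxy-2-hydroxy-5-methoxyphenyl)-3-(dimethylamino)prop-2-en-1-one | CN(C)/C=C/C(=O)c1cc(OC)c(OCc2ccccc2)cc1O
F3 | step 6 | 7-benzyloxy-3-iodo-6-methoxychromen-4-one | COc1cc2c(cc1OCc1ccccc1)occ(I)c2=O
F4 | step 6 | 7-benzyloxy-6,3',4'-trimethoxyisoflavone | COc1ccc(-c2coc3cc(OCc4ccccc4)c(OC)cc3c2=O)cc1OC
F5 | step 10 | 7-allyloxy-6,3',4'-trimethoxyisoflavone | COc1ccc(-c2coc3cc(OCC=C)c(OC)cc3c2=O)cc1OC
F6 | step 10 | racemic 8-allyl-3-(3,4-dimethoxyphenyl)-6-methoxy-8H-chromene-4,7-dione | COc1ccc(C2=COC3=C(C=C(OC)C(=O)C3CC=C)C2=O)cc1OC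
F7 | step 10 | 8-allyl-7-hydroxy-6,3',4'-trimethoxyisoflavone | COc1ccc(-c2coc3c(CC=C)c(O)c(OC)cc3c2=O)cc1OC
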